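**Plan**
Numbering: decalin C1–C10 (ring A = C1–C5, C10; ring B = C5–C10), side chain C11–C14 on C9, C17 on C8, C18/C19 on C4, C20 on C10.
Retrosynthesis: cut C11=C12 (Wittig), then C5–C10 and C8–C9 together (intramolecular Diels–Alder), then the open chain at C6–C7, at C9/C10 (C11, C20) and at C3–C4.
Enabling feature: the contiguous centres C8, C9, C10 and C5 of ring B are the ends of a C5=C6–C7=C8 diene and a C9=C10 dienophile that the ring A chain C1–C4 already ties together, and the C6=C7 alkene left behind lies where the two secondary oxygens belong.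
Forward: a C15 trienal is built linearly (steps 1–8), rings A and B close in one step (step 9), then C6/C7 are oxygenated and C11 is extended to the enone (steps 10–16).
Stereochemistry: absolute configuration from the chiral Lewis acid of step 9; C5, C8, C9, C10 from the three alkene geometries and the endo transition state; C6 from α-face osmylation; C7 from α-face hydride addition to the 7-ketone.

Key step: step 9

Assumption 1: the oxazaborolidine from diphenylprolinol is taken as whichever enantiomer leaves the C10 Re face of the bound enal open.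
Assumption 2: racemic propylene oxide is used because its stereocentre becomes the C8 carbonyl carbon in step 7; compounds 10–14 are therefore racemic at that carbon.

**Step 1**
Reactants: 1 isobutyronitrile; 2 (5-chloropent-1-yn-1-yl)trimethylsilane
Product: 4 2,2-dimethyl-7-(trimethylsilyl)hept-6-ynenitrile, via lithiated isobutyronitrile 3 (not isolated)
Conditions: LiN(iPr)2, THF, −78 °C; then 2, DMPU, −78 °C → rt
Reagents that add atoms: none
Why: SN2 alkylation of a tertiary α-cyano carbanion with a primary chloride is a reliable way to the quaternary carbon C4, and the product has no α-hydrogen left and the C-silyl alkyne is inert.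

**Step 2**
Reactants: 4 2,2-dimethyl-7-(trimethylsilyl)hept-6-ynenitrile
Product: 6 2,2-dimethyl-7-(trimethylsilyl)hept-6-ynal, via aluminium aldimine 5 (not isolated)
Conditions: iBu2AlH, CH2Cl2, −78 → 0 °C; then 1 M HCl, 0 °C
Reagents that add atoms: water, O
Why: partial reduction of a nitrile without α-hydrogens stops at the N-aluminoimine, which is hydrolysed to the aldehyde on acidic work-up, and the silylalkyne is not hydroaluminated at this temperature.

**Step 3**
Reactants: 6 2,2-dimethyl-7-(trimethylsilyl)hept-6-ynal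
Product: 7 [(7E)-8-iodo-6,6-dimethyloct-7-en-1-yn-1-yl]trimethylsilane
Conditions: CrCl2, CHI3, THF, 0 °C → rt
Reagents that add atoms: iodoform, IC(I)I
Why: Takai olefination of a non-enolisable α-quaternary aldehyde should give the (E)-iodoalkene, the bulky quaternary substituent reinforcing the E preference that fixes the C5=C6 geometry.

**Step 4**
Reactants: 7 [(7E)-8-iodo-6,6-dimethyloct-7-en-1-yn-1-yl]trimethylsilane; 8 (±)-2-methyloxirane (propylene oxide)
Product: 10 (4E)-6,6-dimethyl-11-(trimethylsilyl)undec-4-en-10-yn-2-ol, via alkenyllithium 9 (not isolated)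
Conditions: t-BuLi (2 equiv), Et2O, −78 °C; then BF3·OEt2, 8, −78 °C
Reagents that add atoms: none
Why: iodine–lithium exchange retains the alkene geometry and the BF3-activated epoxide is opened at its unsubstituted carbon, which gives the homoallylic alcohol with the C5=C6 bond held out of conjugation.

**Step 5**
Reactants: 10 (4E)-6,6-dimethyl-11-(trimethylsilyl)undec-4-en-10-yn-2-ol
Product: 11 (4E)-6,6-dimethylundec-4-en-10-yn-2-ol
Conditions: K2CO3 (cat.), MeOH, rt
Reagents that add atoms: none
Why: methanolysis of the C(sp)–Si bond is selective and touches nothing else in the molecule.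

**Step 6**
Reactants: 11 (4E)-6,6-dimethylundec-4-en-10-yn-2-ol
Product: 14 (2E,8E)-3,7,7-trimethyldodeca-2,8-diene-1,11-diol, via alkenylalane 12 (not isolated), via lithium alkenylalanate 13 (not isolated)
Conditions: AlMe3 (3 equiv), Cp2ZrCl2 (0.25 equiv), CH2Cl2, 0 °C → rt; then n-BuLi, THF, −78 °C; (CH2O)n, → rt; aq. KNaC4H4O6
Reagents that add atoms: trimethylaluminium, C[Al](C)C; formaldehyde (as paraformaldehyde), C=O
Why: zirconium-catalysed syn-carboalumination (Negishi) puts methyl on the internal and aluminium on the terminal alkyne carbon, and hydroxymethylation of the alanate with retention gives the (E)-trisubstituted allylic alcohol, while the free hydroxyl is only converted into its aluminium alkoxide and the disubstituted alkene is inert.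

**Step 7**
Reactants: 14 (2E,8E)-3,7,7-trimethyldodeca-2,8-diene-1,11-diol
Product: 15 (2E,8E)-3,7,7-trimethyl-11-oxododeca-2,8-dienal
Conditions: Dess–Martin periodinane (2.5 equiv), pyridine, CH2Cl2, 0 °C → rt
Reagents that add atoms: none
Why: buffered Dess–Martin oxidation turns the allylic alcohol into the (E)-enal and the homoallylic alcohol into the β,γ-unsaturated ketone under neutral conditions that should not move the C5=C6 bond into conjugation.

**Step 8**
Reactants: 15 (2E,8E)-3,7,7-trimethyl-11-oxododeca-2,8-dienal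
Product: 16 (2E,8E,10Z)-11-(tert-butyldimethylsilyloxy)-3,7,7-trimethyldodeca-2,8,10-trienal
Conditions: TBSOTf (1.05 equiv), Et3N, CH2Cl2, −78 °C
Reagents that add atoms: tert-butyldimethylsilyl triflate, CC(C)(C)[Si](C)(C)OS(=O)(=O)C(F)(F)F
Why: soft enolisation should take the doubly activated C7 proton of the β,γ-unsaturated ketone much faster than a γ-proton of the enal or a methyl proton, and the conjugated silyl dienol ether forms with the (Z) geometry that avoids a cis methyl/vinyl interaction.

**Step 9**
Reactants: 16 (2E,8E,10Z)-11-(tert-butyldimethylsilyloxy)-3,7,7-trimethyldodeca-2,8,10-trienal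
Product: 17 8α-(tert-butyldimethylsilyloxy)-4,4,8β,10β-tetramethyl-trans-decal-6-ene-9β-carbaldehyde (5α-H)
Conditions: 1-(2-methylphenyl)-3,3-diphenyltetrahydro-1H,3H-pyrrolo[1,2-c][1,3,2]oxazaborole (20 mol %) of the enantiomeric series that gives 17 as drawn, HN(SO2CF3)2 (17 mol %), CH2Cl2, 0.01 M, −78 → −40 °C; Et3N quench
Reagents that add atoms: none
Why: The protonated oxazaborolidine binds the formyl group of the (E)-enal and lowers its LUMO, so that the electron-rich 1-silyloxy diene should add across C9=C10 in a concerted but asynchronous [4+2] in which C5–C10 (nucleophilic diene terminus to the enal β-carbon) runs ahead of C8–C9; the closest known reaction type is the chiral-Lewis-acid-catalysed type 1 intramolecular Diels–Alder reaction of (2E,8E,10E)-trienals, used here at its hindered limit. Ring B closes as the new cyclohexene of the cycloaddition and ring A closes at the same moment as the ring of the four-carbon tether C1–C4 (fused mode). C10 and C9 follow from the (E)-enal (10-methyl and 9-formyl cis), C5 from the (8E)-alkene together with the endo-formyl, tether-anti transition state (trans ring fusion), and C8 from the (10Z)-enol ether, whose outside methyl ends cis to the formyl group (8β-methyl, 8α-silyloxy); the absolute sense, diene onto the C10 Re face, is set by the aryl group of the catalyst shielding the other face. The step needs endo over exo and one enal face over the other: Lewis-acid coordination of the formyl group secures the first and the catalyst the second, while the gem-dimethyl group at C4 and high dilution favour ring closure over intermolecular Mukaiyama–Michael addition.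

**Step 10**
Reactants: 17 8α-(tert-butyldimethylsilyloxy)-4,4,8β,10β-tetramethyl-trans-decal-6-ene-9β-carbaldehyde
Product: 18 6α,7α-dihydroxy-8α-(tert-butyldimethylsilyloxy)-4,4,8β,10β-tetramethyl-trans-decalin-9β-carbaldehyde
Conditions: OsO4 (5 mol %), NMO, acetone/H2O, rt
Reagents that add atoms: OsO4, O=[Os](=O)(=O)=O; N-methylmorpholine N-oxide, C[N+]1([O-])CCOCC1; water, O
Why: Upjohn syn-dihydroxylation should occur on the α face because the β face of C6=C7 is screened by the axial 4β-, 8β- and 10β-methyl groups, which sets C6 (6α-OH, final) and gives the 7α-OH that is inverted later, and the aldehyde is not touched.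

**Step 11**
Reactants: 18 6α,7α-dihydroxy-8α-(tert-butyldimethylsilyloxy)-4,4,8β,10β-tetramethyl-trans-decalin-9β-carbaldehyde
Product: 19 6α-acetoxy-7α-hydroxy-8α-(tert-butyldimethylsilyloxy)-4,4,8β,10β-tetramethyl-trans-decalin-9β-carbaldehyde
Conditions: Ac2O (1.1 equiv), pyridine, DMAP (cat.), CH2Cl2, −20 °C
Reagents that add atoms: acetic anhydride, CC(=O)OC(C)=O
Why: the equatorial 6α-hydroxyl should be acylated in preference to the axial 7α-hydroxyl, which is neopentylic and gauche to the bulky 8α-silyloxy group.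

**Step 12**
Reactants: 19 6α-acetoxy-7α-hydroxy-8α-(tert-butyldimethylsilyloxy)-4,4,8β,10β-tetramethyl-trans-decalin-9β-carbaldehyde
Product: 20 6α-acetoxy-7-oxo-8α-(tert-butyldimethylsilyloxy)-4,4,8β,10β-tetramethyl-trans-decalin-9β-carbaldehyde
Conditions: Dess–Martin periodinane, pyridine, CH2Cl2, rt
Reagents that add atoms: none
Why: Dess–Martin oxidation of the remaining axial alcohol gives the α-acetoxy ketone without base, so the acetate should not migrate and C6 and C9, which carry their substituents equatorial, should not epimerise.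

**Step 13**
Reactants: 20 6α-acetoxy-7-oxo-8α-(tert-butyldimethylsilyloxy)-4,4,8β,10β-tetramethyl-trans-decalin-9β-carbaldehyde
Product: 21 6α-acetoxy-9β-(hydroxymethyl)-8α-(tert-butyldimethylsilyloxy)-4,4,8β,10β-tetramethyl-trans-decalin-7β-ol
Conditions: NaBH4, CeCl3·7H2O, MeOH, −78 → −40 °C
Reagents that add atoms: none
Why: under Luche conditions hydride should add to the C7 ketone along the axial trajectory from the α face, the β face being blocked by the adjacent axial 8β-methyl group, to give the equatorial 7β-alcohol (net inversion of C7) while the aldehyde is reduced as well, and low temperature with the cerium salt suppresses acetyl and silyl migration.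

**Step 14**
Reactants: 21 6α-acetoxy-9β-(hydroxymethyl)-8α-(tert-butyldimethylsilyloxy)-4,4,8β,10β-tetramethyl-trans-decalin-7β-ol
Product: 22 6α-acetoxy-7β-hydroxy-8α-(tert-butyldimethylsilyloxy)-4,4,8β,10β-tetramethyl-trans-decalin-9β-carbaldehyde
Conditions: TEMPO (10 mol %), PhI(OAc)2, CH2Cl2, rt
Reagents that add atoms: none
Why: the oxoammonium oxidation is selective for the primary alcohol over the hindered secondary 7β-hydroxyl and stops at the aldehyde, which cannot form a lactol with the 1,3-diequatorial 7β-OH.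

**Step 15**
Reactants: 22 6α-acetoxy-7β-hydroxy-8α-(tert-butyldimethylsilyloxy)-4,4,8β,10β-tetramethyl-trans-decalin-9β-carbaldehyde; 23 1-(triphenylphosphoranylidene)propan-2-one
Product: 24 (E)-4-[(1R,2S,3S,4R,4aS,8aS)-4-acetoxy-2-(tert-butyldimethylsilyloxy)-3-hydroxy-2,5,5,8a-tetramethyldecahydronaphthalen-1-yl]but-3-en-2-one
Conditions: toluene, 100 °C
Reagents that add atoms: none
Why: the Wittig reaction of the stabilised ylide is (E)-selective and needs no base, so the acetate, the free hydroxyl and the β-silyloxy aldehyde should survive, and the equatorial 9β-formyl group is not epimerised.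

**Step 16**
Reactants: 24 (E)-4-[(1R,2S,3S,4R,4aS,8aS)-4-acetoxy-2-(tert-butyldimethylsilyloxy)-3-hydroxy-2,5,5,8a-tetramethyldecahydronaphthalen-1-yl]but-3-en-2-one
Product: 25 (E)-4-[(1R,2S,3S,4R,4aS,8aS)-4-acetoxy-2,3-dihydroxy-2,5,5,8a-tetramethyldecahydronaphthalen-1-yl]but-3-en-2-one
Conditions: aq. HF (48 %), MeCN, 0 °C → rt
Reagents that add atoms: none
Why: acidic fluoride cleaves the tertiary silyl ether without the basic conditions that would move the acetate from O6 to O7 or start a vinylogous β-elimination of the C8 oxygen.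

**Compound list**
1 | isobutyronitrile | CC(C)C#N | starting material
2 | (5-chloropent-1-yn-1-yl)trimethylsilane | C[Si](C)(C)C#CCCCCl | starting material
3 | lithiated isobutyronitrile (2-lithio-2-methylpropanenitrile) | [Li]C(C)(C)C#N | intermediate (not isolated)
4 | 2,2-dimethyl-7-(trimethylsilyl)hept-6-ynenitrile | N#CC(C)(C)CCCC#C[Si](C)(C)C | intermediate
5 | N-(diisobutylalumino)aldimine of 6 | C[Si](C)(C)C#CCCCC(C)(C)C=N[Al](CC(C)C)CC(C)C | intermediate (not isolated)
6 | 2,2-dimethyl-7-(trimethylsilyl)hept-6-ynal | O=CC(C)(C)CCCC#C[Si](C)(C)C | intermediate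
7 | [(7E)-8-iodo-6,6-dimethyloct-7-en-1-yn-1-yl]trimethylsilane | I/C=C/C(C)(C)CCCC#C[Si](C)(C)C | intermediate
8 | (±)-2-methyloxirane (propylene oxide) | CC1CO1 | starting material
9 | [(1E)-3,3-dimethyl-8-(trimethylsilyl)oct-1-en-7-yn-1-yl]lithium | [Li]/C=C/C(C)(C)CCCC#C[Si](C)(C)C | intermediate (not isolated)
10 | (4E)-6,6-dimethyl-11-(trimethylsilyl)undec-4-en-10-yn-2-ol (racemic at C2) | CC(O)C/C=C/C(C)(C)CCCC#C[Si](C)(C)C | intermediate
11 | (4E)-6,6-dimethylundec-4-en-10-yn-2-ol (racemic at C2) | CC(O)C/C=C/C(C)(C)CCCC#C | intermediate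
12 | [(1E,7E)-10-(dimethylalumanyloxy)-2,6,6-trimethylundeca-1,7-dien-1-yl]dimethylalane | C[Al](C)/C=C(\C)CCCC(C)(C)/C=C/CC(C)O[Al](C)C | intermediate (not isolated)
13 | lithium butyl(dimethyl)alanate of 12 | [Li+].CCCC[Al-](C)(C)/C=C(\C)CCCC(C)(C)/C=C/CC(C)O[Al](C)C | intermediate (not isolated)
14 | (2E,8E)-3,7,7-trimethyldodeca-2,8-diene-1,11-diol (racemic at C11 of the chain) | CC(O)C/C=C/C(C)(C)CCC/C(C)=C/CO | intermediate
15 | (2E,8E)-3,7,7-trimethyl-11-oxododeca-2,8-dienal | CC(=O)C/C=C/C(C)(C)CCC/C(C)=C/C=O | intermediate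
16 | (2E,8E,10Z)-11-(tert-butyldimethylsilyloxy)-3,7,7-trimethyldodeca-2,8,10-trienal | O=C/C=C(\C)CCCC(C)(C)/C=C/C=C(/C)O[Si](C)(C)C(C)(C)C | intermediate (key-step precursor)
17 | 8α-(tert-butyldimethylsilyloxy)-4,4,8β,10β-tetramethyl-trans-decal-6-ene-9β-carbaldehyde; (1R,2R,4aS,8aS)-2-[(tert-butyldimethylsilyl)oxy]-2,5,5,8a-tetramethyl-1,2,4a,5,6,7,8,8a-octahydronaphthalene-1-carbaldehyde | O=C[C@H]1[C@](C)(O[Si](C)(C)C(C)(C)C)C=C[C@H]2C(C)(C)CCC[C@@]21C | intermediate (key-step product)
18 | 6α,7α-dihydroxy-8α-(tert-butyldimethylsilyloxy)-4,4,8β,10β-tetramethyl-trans-decalin-9β-carbaldehyde | O=C[C@H]1[C@](C)(O[Si](C)(C)C(C)(C)C)[C@H](O)[C@H](O)[C@H]2C(C)(C)CCC[C@@]21C | intermediate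
19 | 6α-acetoxy-7α-hydroxy-8α-(tert-butyldimethylsilyloxy)-4,4,8β,10β-tetramethyl-trans-decalin-9β-carbaldehyde | O=C[C@H]1[C@](C)(O[Si](C)(C)C(C)(C)C)[C@H](O)[C@H](OC(C)=O)[C@H]2C(C)(C)CCC[C@@]21C | intermediate
20 | 6α-acetoxy-7-oxo-8α-(tert-butyldimethylsilyloxy)-4,4,8β,10β-tetramethyl-trans-decalin-9β-carbaldehyde | O=C[C@H]1[C@](C)(O[Si](C)(C)C(C)(C)C)C(=O)[C@H](OC(C)=O)[C@H]2C(C)(C)CCC[C@@]21C | intermediate
21 | 6α-acetoxy-9β-(hydroxymethyl)-8α-(tert-butyldimethylsilyloxy)-4,4,8β,10β-tetramethyl-trans-decalin-7β-ol | OC[C@H]1[C@](C)(O[Si](C)(C)C(C)(C)C)[C@@H](O)[C@H](OC(C)=O)[C@H]2C(C)(C)CCC[C@@]21C | intermediate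
22 | 6α-acetoxy-7β-hydroxy-8α-(tert-butyldimethylsilyloxy)-4,4,8β,10β-tetramethyl-trans-decalin-9β-carbaldehyde | O=C[C@H]1[C@](C)(O[Si](C)(C)C(C)(C)C)[C@@H](O)[C@H](OC(C)=O)[C@H]2C(C)(C)CCC[C@@]21C | intermediate
23 | 1-(triphenylphosphoranylidene)propan-2-one | CC(=O)C=P(c1ccccc1)(c1ccccc1)c1ccccc1 | starting material
24 | (E)-4-[(1R,2S,3S,4R,4aS,8aS)-4-acetoxy-2-(tert-butyldimethylsilyloxy)-3-hydroxy-2,5,5,8a-tetramethyldecahydronaphthalen-1-yl]but-3-en-2-one | CC(=O)/C=C/[C@H]1[C@](C)(O[Si](C)(C)C(C)(C)C)[C@@H](O)[C@H](OC(C)=O)[C@H]2C(C)(C)CCC[C@@]21C | intermediate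
25 | (E)-4-[(1R,2S,3S,4R,4aS,8aS)-4-acetoxy-2,3-dihydroxy-2,5,5,8a-tetramethyldecahydronaphthalen-1-yl]but-3-en-2-one (6α-OAc, 7β-OH, 8α-OH, 8β-Me, 9β side chain, 5α-H, 10β-Me) | CC(=O)/C=C/[C@H]1[C@](C)(O)[C@@H](O)[C@H](OC(C)=O)[C@H]2C(C)(C)CCC[C@@]21C | target

**Step count**
Total: 16 steps. Longest linear sequence: 16 steps (from 1 and 2 to 25).

**Steps most likely to fail**

1. Step 9. The diene terminus C8 is fully substituted with its oxygen on the inside and the enal is β,β-disubstituted, so the cycloaddition may be slow. Ionic side reactions (conjugate addition of the dienol ether without closure of ring B, loss of silanol from the β-silyloxy aldehyde) could then take over, or enantioface and endo/exo discrimination could be poor. The fallback sets out from 16 and returns to 17. Trienal 16 is cyclised without a chiral catalyst, with Me2AlCl in CH2Cl2 at −78 °C or, if the dienol ether does not tolerate a Lewis acid, by heating in toluene with BHT. This should give 17 as a racemate, that is together with its mirror image ent-17 F1. NaBH4 reduction gives the primary alcohol 8α-(tert-butyldimethylsilyloxy)-9β-(hydroxymethyl)-4,4,8β,10β-tetramethyl-trans-decal-6-ene F2 together with its enantiomer F3. Acylation with (1S)-camphanoyl chloride (pyridine, DMAP) gives the camphanate of the wanted series F4 and the camphanate of the mirror-image decalin F5, which are diastereomers and are separated by chromatography or crystallisation. Methanolysis of F4 (K2CO3, MeOH) returns F2 as a single enantiomer, and Dess–Martin oxidation leads back to 17.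

2. Step 8. Silylation may also take place at the enal (γ-deprotonation), enolisation may go towards the methyl group, or part of the enol ether may form with (10E) geometry, which would end as the C8 epimer. The fallback sets out from 14 and returns to 16; it makes the dienol ether before the enal exists. The primary allylic hydroxyl of 14 is acetylated selectively (Ac2O, pyridine, 0 °C) to (2E,8E)-11-hydroxy-3,7,7-trimethyldodeca-2,8-dien-1-yl acetate F6. Dess–Martin oxidation gives the keto acetate F7. TBSOTf/Et3N then meets a single carbonyl group and gives the (10Z)-dienol ether acetate F8. iBu2AlH at −78 °C removes the acetate to give the trienol F9, and MnO2 in CH2Cl2 oxidises the allylic alcohol to 16.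

3. Step 11. Acylation may occur at the wrong hydroxyl of the cis-diol or at both. The fallback sets out from 18 and returns to 19. Diol 18 is heated with Bu2SnO in toluene with removal of water to give the cyclic dibutylstannylene acetal F10. AcCl at 0 °C acylates the tin-bound equatorial oxygen O6, and aqueous work-up gives 19.

**Further compounds**
F1 | step 9 | ent-17, (1S,2S,4aR,8aR)-2-[(tert-butyldimethylsilyl)oxy]-2,5,5,8a-tetramethyl-1,2,4a,5,6,7,8,8a-octahydronaphthalene-1-carbaldehyde | O=C[C@@H]1[C@@](C)(O[Si](C)(C)C(C)(C)C)C=C[C@@H]2C(C)(C)CCC[C@]21C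
F2 | step 9 | 8α-(tert-butyldimethylsilyloxy)-9β-(hydroxymethyl)-4,4,8β,10β-tetramethyl-trans-decal-6-ene (5α-H) | OC[C@H]1[C@](C)(O[Si](C)(C)C(C)(C)C)C=C[C@H]2C(C)(C)CCC[C@@]21C
F3 | step 9 | enantiomer of F2 | OC[C@@H]1[C@@](C)(O[Si](C)(C)C(C)(C)C)C=C[C@@H]2C(C)(C)CCC[C@]21C
F4 | step 9 | (1S)-camphanate of F2 | O=C(OC[C@H]1[C@](C)(O[Si](C)(C)C(C)(C)C)C=C[C@H]2C(C)(C)CCC[C@@]21C)[C@@]12CC[C@@](C)(C(=O)O1)C2(C)C
F5 | step 9 | (1S)-camphanate of F3 | O=C(OC[C@@H]1[C@@](C)(O[Si](C)(C)C(C)(C)C)C=C[C@@H]2C(C)(C)CCC[C@]21C)[C@@]12CC[C@@](C)(C(=O)O1)C2(C)C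
F6 | step 8 | (2E,8E)-11-hydroxy-3,7,7-trimethyldodeca-2,8-dien-1-yl acetate (racemic at C11) | CC(O)C/C=C/C(C)(C)CCC/C(C)=C/COC(C)=O
F7 | step 8 | (2E,8E)-3,7,7-trimethyl-11-oxododeca-2,8-dien-1-yl acetate | CC(=O)C/C=C/C(C)(C)CCC/C(C)=C/COC(C)=O
F8 | step 8 | (2E,8E,10Z)-11-(tert-butyldimethylsilyloxy)-3,7,7-trimethyldodeca-2,8,10-trien-1-yl acetate | CC(=O)OC/C=C(\C)CCCC(C)(C)/C=C/C=C(/C)O[Si](C)(C)C(C)(C)C
F9 | step 8 | (2E,8E,10Z)-11-(tert-butyldimethylsilyloxy)-3,7,7-trimethyldodeca-2,8,10-trien-1-ol | OC/C=C(\C)CCCC(C)(C)/C=C/C=C(/C)O[Si](C)(C)C(C)(C)C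
F10 | step 11 | 6α,7α-O-dibutylstannylene acetal of 18 | O=C[C@H]1[C@](C)(O[Si](C)(C)C(C)(C)C)[C@@H]3O[Sn](CCCC)(CCCC)O[C@@H]3[C@H]2C(C)(C)CCC[C@@]21C
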